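Once the substrate has taken its first partner, the coupling partner beyond one equivalent is a leftover, about 11.0 mM in this flask, and it can go on reacting with the mono adduct.

the same everywhere: substrate 11 mM

| charge | coupling partner | remark | time |
|---|---|---|---|
| south-west | 2 equiv | the very flask that is asked about, followed so far |  |
| flask | 2.00 equiv |  | 20 min |

- south-west (time / min: mono adduct / %, double product / %): 1.50: 78, 2; 3.00: 77, 8; 5.00: 76, 12; 6.00: 73, 10; 8.00: 67, 13; 10.0: 67, 14

(readings scatter by 1.5 percentage points)

- equivalents of coupling partner to substrate, everything else as given, that leave most mono adduct at 20 min
- the amount of mono adduct then, in percent of the substrate charged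
- the amount of mono adduct with the amounts as given



My bench rule is to freeze that leftover. If it holds still, the mono adduct falls by a fixed share each minute (pseudo-first-order). I average the first two and the last two mono adduct readings of the south-west run:

loss rate = ln(77.5% / 67.0%) / 6.75 min = 0.0216 min⁻¹

This loss rate, read from scattered readings, is the share of mono adduct lost per minute at one equivalent of leftover, and it is what I carry. Run back to the start and forward to 20 min, it gives:

start = 81.4%

at 20 min: 52.8%

The border is the partner spent against the leftover. If each mono adduct lost takes one partner, that ratio is 0.285, below one, so I let the freeze stand here and commit to 52.8%. In this reckoning a smaller leftover gives a smaller loss rate, so my pick for the charge lies below 2.00 equiv, nearer one equivalent than two.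

The forecast differs, giving 2.15 equiv, 66% and 65.5%: “by 20 min the system is essentially equilibrated at about 65–66%”.

The flask gives 52.0% as charged, and 62.9% at 1.25 equiv.

    substrate + coupling partner → mono adduct (k = 1.59 L mol⁻¹ s⁻¹)
    coupling partner + mono adduct → double product (k = 0.0467 L mol⁻¹ s⁻¹)
    double product ⇌ isomer of the product (K = 0.617, k = 0.00316 s⁻¹)
    substrate + mono adduct → side product (k = 0.318 L mol⁻¹ s⁻¹)

Between 2.00 min and 20.0 min this flask's mono adduct falls from 79.2% to 52.0%, a rate of 0.0234 min⁻¹ against the carried 0.0216 min⁻¹. A neighbouring flask charged with 5.00 equiv has a leftover of 44.0 mM. Taken in proportion to the leftover, the loss rate becomes 0.0863 min⁻¹, and, assuming the same start, the reckoning gives 14.5% at 20 min. That neighbour ends with 11.7% mono adduct.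

The earlier runs and the new flask were generated by integration for substances that don't exist, and the scatter is random.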